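**Plan**
- The target is cut at the hindered ester between the C1 oxygen of one cyclohexane and the carboxyl of the other. This gives two copies of one monomer, a 5-O-caffeoylquinic acid of the (+)-quinic series. The two caffeate esters are cut next.
- Each cyclohexane is traced back to a bridged γ-lactone and from there, by a 1,2-carbon shift, to a cycloheptane-1,2-dione. Ring C1 is a tertiary carbinol carbon that carries the carboxyl carbon and lies between two CH2 groups (C2, C6), which is the pattern left by a benzilic-type ring contraction. The C5 oxygen is 1,3-cis to that carboxyl and can serve as the internal alkoxide.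
- Forward: 2-deoxy-D-ribose → cis-dioxolane diene → seven-membered ring by ring-closing metathesis → 1,2-dione → six-membered carbocycle plus lactone by ring contraction → lactone opening, caffeoylation at C5, ester union of two monomers, deprotection.
- Stereochemistry: C3 and C4 of both rings come from the sugar, C5 from a reagent-controlled allylation, C1 from the lactone tether in the ring contraction; the E alkenes come from caffeic acid.

Key step: step 9

Remark: both cyclohexane units of the given stereoisomer have the configuration of (+)-quinic acid, the antipode of the natural acid, so neither ring is taken from natural quinic acid. Ring positions are numbered as in quinic acid (C1 carboxyl-bearing, C3/C4 cis-diol, C5 the oxygen cis to the carboxyl). One batch of lactone 12 supplies both rings.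

**Step 1**
Reactants: 1 2-deoxy-D-ribose
Product: 2 2-deoxy-3,4-O-isopropylidene-D-erythro-pentopyranose
Conditions: 2-methoxypropene, PPTS (cat.), EtOAc, 0 °C → rt
Reagents that add atoms: 2-methoxypropene, C=C(C)OC
Why: Acid-catalysed acetalisation with the enol ether engages the cis-3,4-diol of the pyranose form as a cis-fused dioxolane (kinetic acetonide formation); C3 and C4 are taken unchanged from the sugar and become C3 and C4 of both cyclohexane rings.

**Step 2**
Reactants: 2 2-deoxy-3,4-O-isopropylidene-D-erythro-pentopyranose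
Product: 3 [(4R,5S)-5-allyl-2,2-dimethyl-1,3-dioxolan-4-yl]methanol
Conditions: Ph3PCH3Br, KOtBu, THF, 0 °C → reflux
Reagents that add atoms: methyltriphenylphosphonium bromide, C[P+](c1ccccc1)(c1ccccc1)c1ccccc1.[Br-]
Why: Wittig methylenation of the open-chain aldehyde in equilibrium with the lactol should give the terminal alkene and free the primary alcohol without touching a stereocentre.

**Step 3**
Reactants: 3 [(4R,5S)-5-allyl-2,2-dimethyl-1,3-dioxolan-4-yl]methanol
Product: 4 (4S,5S)-5-allyl-2,2-dimethyl-1,3-dioxolane-4-carbaldehyde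
Conditions: (COCl)2, DMSO, CH2Cl2, −78 °C; then Et3N; used crude
Reagents that add atoms: none
Why: Swern oxidation at low temperature should give the α-alkoxy aldehyde without over-oxidation, and immediate use avoids epimerisation of the cis-dioxolane centre.

**Step 4**
Reactants: 4 (4S,5S)-5-allyl-2,2-dimethyl-1,3-dioxolane-4-carbaldehyde
Product: 5 (1S)-1-[(4R,5S)-5-allyl-2,2-dimethyl-1,3-dioxolan-4-yl]but-3-en-1-ol
Conditions: (−)-Ipc2B(allyl) (1 M in pentane), Et2O, −78 °C; then NaOH, H2O2
Reagents that add atoms: (−)-B-allyldiisopinocampheylborane (antipode from (+)-α-pinene), C=CCB([C@@H]1C[C@@H]2C[C@H]([C@H]1C)C2(C)C)[C@@H]1C[C@@H]2C[C@H]([C@H]1C)C2(C)C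
Why: Brown allylation: reagent-controlled allyl transfer through a chair-like six-membered transition state to the Si face of the aldehyde should set the new carbinol centre (S), syn (threo) to the neighbouring dioxolane oxygen and against the Felkin preference of the substrate; this centre becomes C5 of the rings.

**Step 5**
Reactants: 5 (1S)-1-[(4R,5S)-5-allyl-2,2-dimethyl-1,3-dioxolan-4-yl]but-3-en-1-ol
Product: 6 triethylsilyl ether of 5
Conditions: TESCl, imidazole, DMF, 0 °C → rt
Reagents that add atoms: chlorotriethylsilane, CC[Si](Cl)(CC)CC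
Why: Silylation of the secondary alcohol masks this oxygen through the oxidations and stores it as the latent trigger of step 9.

**Step 6**
Reactants: 6 triethylsilyl ether of 5
Product: 7 (1S,2S,3S)-2,3-(isopropylidenedioxy)-1-(triethylsilyloxy)cyclohept-5-ene
Conditions: RuCl2(=CHPh)(PCy3)(H2IMes) (second-generation Grubbs catalyst, 3 mol %), CH2Cl2 (5 mM), 40 °C
Reagents that add atoms: none
Why: Ring-closing metathesis of the 1,8-diene, whose two chains are held close by the cis-fused dioxolane, should close the seven-membered ring with loss of ethylene and without creating a stereocentre.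

**Step 7**
Reactants: 7 (1S,2S,3S)-2,3-(isopropylidenedioxy)-1-(triethylsilyloxy)cyclohept-5-ene
Product: 8 (4S,5S,6S)-4,5-(isopropylidenedioxy)-6-(triethylsilyloxy)cycloheptane-cis-1,2-diol
Conditions: OsO4 (2 mol %), NMO, acetone/H2O, rt
Reagents that add atoms: N-methylmorpholine N-oxide, C[N+]1([O-])CCOCC1, and water, O, the oxygen atoms being delivered through osmium tetroxide, O=[Os](=O)(=O)=O
Why: Upjohn dihydroxylation adds syn to the only alkene, and the face of attack is immaterial because both new carbinol carbons become carbonyl carbons in step 8.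

**Step 8**
Reactants: 8 (4S,5S,6S)-4,5-(isopropylidenedioxy)-6-(triethylsilyloxy)cycloheptane-cis-1,2-diol
Product: 9 (4S,5S,6S)-4,5-(isopropylidenedioxy)-6-(triethylsilyloxy)cycloheptane-1,2-dione
Conditions: DMSO, (CF3CO)2O, CH2Cl2, −78 °C; then Et3N, −78 → −20 °C
Reagents that add atoms: none
Why: Swern-type double oxidation with anhydride-activated DMSO should convert the vicinal diol into the 1,2-dione without C–C cleavage, the low temperature limiting enolisation toward the β-oxygenated carbons.

**Step 9**
Reactants: 9 (4S,5S,6S)-4,5-(isopropylidenedioxy)-6-(triethylsilyloxy)cycloheptane-1,2-dione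
Product: 12 3,4-O-isopropylidene-1,5-lactone of (+)-quinic acid, via hydroxy-dione alkoxide 10 (not isolated), via bridged hemiketal alkoxide 11 (not isolated)
Conditions: Bu4NF (1.1 equiv), THF, −20 °C → rt; then AcOH
Reagents that add atoms: none
Why: Fluoride removes the triethylsilyl group and the C6 alkoxide adds across the ring to the C2 carbonyl (cycloheptane numbering) to give the bridged hemiketal alkoxide 11; its O− then re-forms a carbonyl at C2 while the C2–C3 σ-bond migrates to the neighbouring C1 carbonyl carbon, which contracts the carbocycle from seven to six members and leaves C2 as the carbonyl of a γ-lactone to the C6 oxygen, the tertiary alkoxide being protonated on quench. The closest known reaction type is the benzilic ester rearrangement of cyclic 1,2-diones (alkoxide-induced ring contraction to 1-hydroxycycloalkane-1-carboxylates), here in its intramolecular, lactone-forming form. The oxolane of 11 closes by 5-exo-trig attack of oxygen on C2=O, the cyclohexane arises by the 1,2-carbon shift and not by a cyclisation, and the lactone ring is the former hemiketal ring after the shift. The only new stereocentre, the tertiary carbinol carbon (ring C1 of the product), is fixed by the tether: the bridge forces the carboxyl carbon cis to the C5 oxygen, so the hydroxyl ends cis to the dioxolane oxygens as in quinic acid. The step needs site selectivity between the two carbonyls, a single migrating bond and chemoselectivity over enolisation and β-elimination: only C2 is reachable through a five-membered ring (C1 would need an oxetane), only the C2–C3 bond lies out of the oxolane plane and overlaps with the C1=O π* orbital, the dioxolane ties up the other two oxygens, and intramolecular addition under aprotic conditions at low temperature should outrun enolate chemistry.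

**Step 10**
Reactants: 12 3,4-O-isopropylidene-1,5-lactone of (+)-quinic acid
Product: 13 allyl 3,4-O-isopropylidene-(+)-quinate
Conditions: allyl alcohol, NaH (0.2 equiv), 0 °C → rt; then AcOH
Reagents that add atoms: allyl alcohol, C=CCO
Why: Alkoxide-catalysed alcoholysis (transesterification) of the bridged γ-lactone in neat allyl alcohol should release the C5 hydroxyl and give the allyl ester, no stereocentre being affected.

**Step 11**
Reactants: 14 caffeic acid
Product: 16 (E)-3-[3,4-bis(methoxymethoxy)phenyl]acrylic acid, via methoxymethyl ester 15 (not isolated)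
Conditions: MOMCl, iPr2NEt, CH2Cl2, 0 °C → rt; then LiOH, THF/H2O, rt; then 1 M HCl to pH 3, 0 °C
Reagents that add atoms: chloromethyl methyl ether, COCCl
Why: O-Alkylation of both phenols and the carboxylate followed by saponification of the methoxymethyl ester in the same flask should give the acid with acid-labile phenol protection and an unchanged E alkene.

**Step 12**
Reactants: 13 allyl 3,4-O-isopropylidene-(+)-quinate; 16 (E)-3-[3,4-bis(methoxymethoxy)phenyl]acrylic acid
Product: 17 allyl 5-O-[(E)-3,4-bis(methoxymethoxy)cinnamoyl]-3,4-O-isopropylidene-(+)-quinate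
Conditions: EDC·HCl, DMAP, CH2Cl2, 0 °C → rt
Reagents that add atoms: none
Why: Steglich esterification should acylate the secondary C5 hydroxyl selectively, because the tertiary C1 hydroxyl next to the ester does not react under carbodiimide/DMAP conditions.

**Step 13**
Reactants: 17 allyl 5-O-[(E)-3,4-bis(methoxymethoxy)cinnamoyl]-3,4-O-isopropylidene-(+)-quinate (about half of the material)
Product: 18 5-O-[(E)-3,4-bis(methoxymethoxy)cinnamoyl]-3,4-O-isopropylidene-(+)-quinic acid
Conditions: Pd(PPh3)4 (5 mol %), morpholine, THF, rt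
Reagents that add atoms: none
Why: Tsuji–Trost deallylation through a π-allylpalladium complex transfers the allyl group to morpholine and should free the acid under neutral conditions that spare the cinnamate, the acetals and the ketal.

**Step 14**
Reactants: 18 5-O-[(E)-3,4-bis(methoxymethoxy)cinnamoyl]-3,4-O-isopropylidene-(+)-quinic acid; 17 allyl 5-O-[(E)-3,4-bis(methoxymethoxy)cinnamoyl]-3,4-O-isopropylidene-(+)-quinate
Product: 22 protected dimer allyl ester (C1–O of the allyl quinate unit acylated by the carboxyl of the second unit), via bis(trimethylsilyl) derivative 19 (not isolated), via acid chloride 20 (not isolated), via trimethylsilyl ether 21 (not isolated)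
Conditions: 18: TMSCl, Et3N, DMAP (cat.), CH2Cl2, 0 °C → rt; (COCl)2, DMF (cat.), 0 °C; evaporate; then 17, LiN(SiMe3)2, THF, −78 °C → rt; then citric acid, MeOH, rt
Reagents that add atoms: none
Why: Acylation of a lithium tert-alkoxide by an α-silyloxy acid chloride: silylation of OH and CO2H of 18 and exchange of the silyl ester with oxalyl chloride/DMF gives the acid chloride under neutral conditions, the alkoxide of 17 is acylated at the hindered C1 oxygen, and mild acidic methanolysis removes the trimethylsilyl ether, no stereocentre being involved.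

**Step 15**
Reactants: 22 protected dimer allyl ester
Product: 23 protected dimer acid
Conditions: Pd(PPh3)4 (5 mol %), morpholine, THF, rt
Reagents that add atoms: none
Why: Tsuji–Trost deallylation as in step 13 should free the carboxylic acid of the C1-acylated unit while the hindered inter-unit ester and both cinnamates stay intact.

**Step 16**
Reactants: 23 protected dimer acid
Product: 24 target, 5-O-(E)-caffeoyl-1-O-[5-O-(E)-caffeoyl-(+)-quinoyl]-(+)-quinic acid
Conditions: TFA/H2O (4:1), 0 °C → rt
Reagents that add atoms: none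
Why: Acid hydrolysis should cleave the two isopropylidene ketals and the four methoxymethyl aryl ethers, while the cinnamates and the tertiary inter-unit ester are stable to aqueous acid at room temperature and base-promoted acyl migration is avoided.

**Compound list**
1 | 2-deoxy-D-ribose (drawn as the open-chain aldehyde; the commercial solid is the cyclic hemiacetal) | O=CC[C@H](O)[C@H](O)CO | starting material
2 | 2-deoxy-3,4-O-isopropylidene-D-erythro-pentopyranose (anomeric mixture) | OC1C[C@@H]2OC(C)(C)O[C@@H]2CO1 | intermediate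
3 | [(4R,5S)-5-allyl-2,2-dimethyl-1,3-dioxolan-4-yl]methanol | C=CC[C@@H]1OC(C)(C)O[C@@H]1CO | intermediate
4 | (4S,5S)-5-allyl-2,2-dimethyl-1,3-dioxolane-4-carbaldehyde | C=CC[C@@H]1OC(C)(C)O[C@@H]1C=O | intermediate
5 | (1S)-1-[(4R,5S)-5-allyl-2,2-dimethyl-1,3-dioxolan-4-yl]but-3-en-1-ol | C=CC[C@@H]1OC(C)(C)O[C@@H]1[C@@H](O)CC=C | intermediate
6 | triethylsilyl ether of 5 | C=CC[C@@H]1OC(C)(C)O[C@@H]1[C@@H](O[Si](CC)(CC)CC)CC=C | intermediate
7 | (1S,2S,3S)-2,3-(isopropylidenedioxy)-1-(triethylsilyloxy)cyclohept-5-ene (cis-fused dioxolane, silyloxy group trans to it) | C1=CC[C@@H]2OC(C)(C)O[C@@H]2[C@@H](O[Si](CC)(CC)CC)C1 | intermediate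
8 | (4S,5S,6S)-4,5-(isopropylidenedioxy)-6-(triethylsilyloxy)cycloheptane-cis-1,2-diol (both face isomers of the cis-diol serve; C1 and C2 left undefined, both are erased in step 8) | OC1C[C@@H]2OC(C)(C)O[C@@H]2[C@@H](O[Si](CC)(CC)CC)CC1O | intermediate
9 | (4S,5S,6S)-4,5-(isopropylidenedioxy)-6-(triethylsilyloxy)cycloheptane-1,2-dione | O=C1C(=O)C[C@@H]2OC(C)(C)O[C@@H]2[C@@H](O[Si](CC)(CC)CC)C1 | intermediate
10 | (4S,5R,6S)-6-hydroxy-4,5-(isopropylidenedioxy)cycloheptane-1,2-dione (formed as its alkoxide) | O=C1C(=O)C[C@@H]2OC(C)(C)O[C@@H]2[C@@H](O)C1 | intermediate (not isolated)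
11 | bridged hemiketal of 10 (C6 oxygen bonded to C2; 8-oxabicyclo[3.2.1]octan-6-one core with the dioxolane on the three-carbon bridge; formed as its alkoxide) | O=C1C[C@@H]2O[C@@]1(O)C[C@@H]3OC(C)(C)O[C@@H]32 | intermediate (not isolated)
12 | 3,4-O-isopropylidene-1,5-lactone of (+)-quinic acid (enantiomer of the lactone acetonide of natural quinic acid; free tertiary 1-OH) | O[C@@]1(C(=O)O2)C[C@H]2[C@H]3OC(C)(C)O[C@H]3C1 | intermediate
13 | allyl 3,4-O-isopropylidene-(+)-quinate (free 1-OH and 5-OH) | O[C@@]1(C(=O)OCC=C)C[C@H](O)[C@H]2OC(C)(C)O[C@H]2C1 | intermediate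
14 | caffeic acid | O=C(O)/C=C/c1ccc(O)c(O)c1 | starting material
15 | methoxymethyl (E)-3-[3,4-bis(methoxymethoxy)phenyl]acrylate | COCOC(=O)/C=C/c1ccc(OCOC)c(OCOC)c1 | intermediate (not isolated)
16 | (E)-3-[3,4-bis(methoxymethoxy)phenyl]acrylic acid | O=C(O)/C=C/c1ccc(OCOC)c(OCOC)c1 | intermediate
17 | allyl 5-O-[(E)-3,4-bis(methoxymethoxy)cinnamoyl]-3,4-O-isopropylidene-(+)-quinate | O[C@@]1(C(=O)OCC=C)C[C@H](OC(=O)/C=C/c2ccc(OCOC)c(OCOC)c2)[C@H]3OC(C)(C)O[C@H]3C1 | intermediate
18 | 5-O-[(E)-3,4-bis(methoxymethoxy)cinnamoyl]-3,4-O-isopropylidene-(+)-quinic acid | O[C@@]1(C(=O)O)C[C@H](OC(=O)/C=C/c2ccc(OCOC)c(OCOC)c2)[C@H]3OC(C)(C)O[C@H]3C1 | intermediate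
19 | trimethylsilyl ester and 1-O-trimethylsilyl ether of 18 | C[Si](C)(C)O[C@@]1(C(=O)O[Si](C)(C)C)C[C@H](OC(=O)/C=C/c2ccc(OCOC)c(OCOC)c2)[C@H]3OC(C)(C)O[C@H]3C1 | intermediate (not isolated)
20 | 1-O-trimethylsilyl acid chloride of 18 | C[Si](C)(C)O[C@@]1(C(Cl)=O)C[C@H](OC(=O)/C=C/c2ccc(OCOC)c(OCOC)c2)[C@H]3OC(C)(C)O[C@H]3C1 | intermediate (not isolated)
21 | 1-O-trimethylsilyl ether of 22 | C[Si](C)(C)O[C@@]1(C(=O)O[C@@]2(C(=O)OCC=C)C[C@H](OC(=O)/C=C/c3ccc(OCOC)c(OCOC)c3)[C@H]4OC(C)(C)O[C@H]4C2)C[C@H](OC(=O)/C=C/c5ccc(OCOC)c(OCOC)c5)[C@H]6OC(C)(C)O[C@H]6C1 | intermediate (not isolated)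
22 | protected dimer allyl ester (two acetonides, four methoxymethyl ethers, free tertiary OH on the acyl-donor unit) | O[C@@]1(C(=O)O[C@@]2(C(=O)OCC=C)C[C@H](OC(=O)/C=C/c3ccc(OCOC)c(OCOC)c3)[C@H]4OC(C)(C)O[C@H]4C2)C[C@H](OC(=O)/C=C/c5ccc(OCOC)c(OCOC)c5)[C@H]6OC(C)(C)O[C@H]6C1 | intermediate
23 | protected dimer acid | O[C@@]1(C(=O)O[C@@]2(C(=O)O)C[C@H](OC(=O)/C=C/c3ccc(OCOC)c(OCOC)c3)[C@H]4OC(C)(C)O[C@H]4C2)C[C@H](OC(=O)/C=C/c5ccc(OCOC)c(OCOC)c5)[C@H]6OC(C)(C)O[C@H]6C1 | intermediate
24 | 5-O-(E)-caffeoyl-1-O-[5-O-(E)-caffeoyl-(+)-quinoyl]-(+)-quinic acid | O=C(/C=C/c1ccc(O)c(O)c1)O[C@H]1C[C@@](O)(C(=O)O[C@@]2(C(=O)O)C[C@H](OC(=O)/C=C/c3ccc(O)c(O)c3)[C@@H](O)[C@@H](O)C2)C[C@H](O)[C@@H]1O | target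

**Totals**
Total step count: 16. Longest linear sequence: 15 steps (steps 1–10 and 12–16); step 11 is a one-step side branch.

**Steps most likely to fail**

Step 9. The cascade may be lost to enolisation of the dione with β-elimination of a ring oxygen, or to hydrolysis of the lactone by adventitious hydroxide. The fallback replaces the aprotic alkoxide cascade by a protic benzilic acid rearrangement with a separate lactonisation. It sets out from 9. HF·pyridine in THF removes the silyl group, and the hydroxy-dione 10 is isolated, probably as its hemiketal 11. Aqueous KOH in dioxane then brings about the hydroxide-induced rearrangement and saponifies any lactone. Acidification with dilute HCl should give 3,4-O-isopropylidene-(+)-quinic acid F1, possibly together with its C1 epimer F2. DCC in CH2Cl2 lactonises only F1, whose carboxyl is cis to the C5 hydroxyl, and F2 is removed by bicarbonate extraction. The fallback comes back to the route at 12.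

Step 14. Acylation of the lithium alkoxide of 17 may be too slow for steric reasons, so that the acid chloride decomposes first. The fallback uses the more exposed bridgehead hydroxyl of the lactone as the alcohol partner and opens the lactone afterwards. It sets out from 12 and the acid chloride 20. LiN(SiMe3)2 in THF at −78 °C → rt should give the lactone ester trimethylsilyl ether F3. LiOH (1 equiv) in THF/H2O at 0 °C, then dilute HCl, opens the strained γ-lactone and removes the silyl ether to give the hydroxy acid F4. Allyl bromide and KHCO3 in DMF give the allyl ester F5. EDC·HCl/DMAP esterification of its C5 hydroxyl with 16 gives 22, where the fallback comes back to the route.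

Step 4. Facial selectivity may be poor because reagent control has to override the Felkin preference of the aldehyde (mismatched pairing). The fallback uses substrate control followed by inversion. It sets out from 4. Barbier allylation (Zn, allyl bromide, THF/aq NH4Cl) should give the Felkin (anti) alcohol F6, the carbinol epimer of 5. Mitsunobu reaction with 4-nitrobenzoic acid, PPh3 and DIAD gives the inverted ester F7. K2CO3 in MeOH then gives 5, where the fallback comes back to the route.

**Further compounds**
F1 | step 9 | 3,4-O-isopropylidene-(+)-quinic acid | O[C@@]1(C(=O)O)C[C@H](O)[C@H]2OC(C)(C)O[C@H]2C1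
F2 | step 9 | C1 epimer of F1 | O[C@]1(C(=O)O)C[C@H](O)[C@H]2OC(C)(C)O[C@H]2C1
F3 | step 14 | 1-O-acyl lactone: ester of the 1-O-trimethylsilyl acid of 18 with the tertiary oxygen of 12 | C[Si](C)(C)O[C@@]1(C(=O)O[C@@]3(C(=O)O4)C[C@H]4[C@H]5OC(C)(C)O[C@H]5C3)C[C@H](OC(=O)/C=C/c6ccc(OCOC)c(OCOC)c6)[C@H]2OC(C)(C)O[C@H]2C1
F4 | step 14 | hydroxy acid from F3 (lactone opened, silyl ether removed) | O[C@@]1(C(=O)O[C@@]3(C(=O)O)C[C@H](O)[C@H]5OC(C)(C)O[C@H]5C3)C[C@H](OC(=O)/C=C/c6ccc(OCOC)c(OCOC)c6)[C@H]2OC(C)(C)O[C@H]2C1
F5 | step 14 | allyl ester of F4 (free C5 hydroxyl on the C1-acylated unit) | O[C@@]1(C(=O)O[C@@]3(C(=O)OCC=C)C[C@H](O)[C@H]5OC(C)(C)O[C@H]5C3)C[C@H](OC(=O)/C=C/c6ccc(OCOC)c(OCOC)c6)[C@H]2OC(C)(C)O[C@H]2C1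
F6 | step 4 | (1R)-1-[(4R,5S)-5-allyl-2,2-dimethyl-1,3-dioxolan-4-yl]but-3-en-1-ol | C=CC[C@@H]1OC(C)(C)O[C@@H]1[C@H](O)CC=C
F7 | step 4 | 4-nitrobenzoate of 5 | C=CC[C@@H]1OC(C)(C)O[C@@H]1[C@@H](OC(=O)c2ccc(cc2)[N+](=O)[O-])CC=C
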